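The numbers belong to no real substance; the result is computed.

2.59 mM of free substrate is the crossover level C: the ring constant over three times the dimer constant, the level at which ring closure takes as much substrate as the route through open dimer to open trimer, three substrate per turn.

| setting | Saturday's | Sunday's | Thursday's | Wednesday's |
|---|---|---|---|---|
| substrate | 20 mM | 20 mM | 20 mM | 20 mM |
| time | 2.5 d | 2.5 d |  |  |
| remark | plug flow through a tube for 2.5 d, no back-mixing | everything together in a closed stirred flask, run for 2.5 d | a single well-mixed tank run continuously and read at steady state, 2.5 d in it on average | one stirred flow tank at steady state, fed with the mixture as stated, mean residence time 7.50 d |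

    2 substrate → open dimer (k1 = 14.3 L mol⁻¹ h⁻¹)
    substrate + ring ⇌ idle adduct, settled at all times (K2 = 35 L mol⁻¹)
    substrate + open dimer → open trimer (k3 = 31.2 L mol⁻¹ h⁻¹)
    substrate → ring (k4 = 0.111 h⁻¹)
    substrate + ring → side product (k5 = 2.41 L mol⁻¹ h⁻¹)

1. the set-up with the highest share of ring in all that became ring or open dimer or open trimer or side product, at the outlet or at the end ("none" if the first two lie within 2 percentage points) (Saturday's / Sunday's / Thursday's / Wednesday's / none)
2. share of ring in all that became ring or open dimer or open trimer or side product, at the outlet or at the end, Saturday's
3. share of ring in all that became ring or open dimer or open trimer or side product, at the outlet or at the end, Sunday's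
4. share of ring in all that became ring or open dimer or open trimer or side product, at the outlet or at the end, Thursday's
5. share of ring in all that became ring or open dimer or open trimer or side product, at the outlet or at the end, Wednesday's

- percent here means substrate units held: one open dimer or idle adduct or side product counts as two
- percent here means substrate units held: one open trimer counts as three
- what is said of ring includes idle adduct
- a doubled species enters its step squared and goes two at a time
- the stated concentrations are those of everything mixed, before any reaction; amounts are the same in each set-up
- in an amount of ring, one idle adduct counts as one ring
- run time (Saturday's): 2.5 d

**First instants.** Sunday's closed flask starts at 20 mM, which is 7.72 C. Substrate's first half-life by the dimer step is 1.75 h and by the ring step 0.26 d, so the dimer step runs faster. At the start, ring closure uses 0.194 of what the dimer step uses. Saturday's tube is the same run laid out along its length, since its slices never mix.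

**The middle.** The trimer constant is twice the dimer constant, so I count three substrate per dimer turn, which overcounts any dimer that stays open. The adduct constant times the starting substrate is 0.700, so ring formed early sits partly as idle adduct, but I count that as ring anyway. By this count, ring closure takes the lead once substrate stands below C. Summing over the fall, the ring share (the selectivity) is C over the charge, times the natural log of one plus charge over C: 28.0%.

**The end.** The run lasts 9.61 half-lives of substrate by the ring step, and that step by itself leaves 0.0256 mM substrate. So I take 28.0% for both Saturday's and Sunday's.

**The tanks.** A steady tank holds one substrate level S: by my count, charge minus S equals residence time times the ring rate plus three times the dimer turn rate. Thursday's S is 1.67 mM and Wednesday's 0.748 mM. C over C plus S then gives 60.7% and 77.6%. These leave out the side step, so I hold them as high, but I still put Wednesday's first.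

**The forecast.** The forecast names Wednesday's, with 25.8%, 25.8%, 48.9% and 54.2% in the order asked, on the ground that "the well-mixed tanks, which hold substrate low, favour ring".

**The result.** The simulation gives 26.1% for Saturday's, 26.1% for Sunday's, 47.6% for Thursday's and 53.8% for Wednesday's, so Wednesday's leads. Sunday's ends with 2.80% side product, half of it ring units, so ring made is 27.5% against my 28.0%. The tanks part from my reckoning: Wednesday's holds 0.658 mM substrate, C then gives 79.7%, and the flask shows 53.8%.

**A neighbour.** Sunday's flask charged with 8.0 mM substrate starts at 3.09 C, and the same formula gives 45.6%. That flask ends with a ring share of 45.6%, and its ring stands above its open trimer at 31.0%.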